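## Analysis of the target

The target is a thirteen-carbon chain, numbered here from the lactone carbonyl C1 to the phenyl-bearing C13, in which C1 to C5 are closed through the C5 oxygen into a six-membered δ-lactone with a free hydroxyl at C3. Outside the ring the chain carries an E alkene (C6=C7), a methylene (C8), two methoxy-bearing carbons (C9 and C11) on either side of the C10 methylene, and an E styrene (C12=C13–Ph). Of the four stereocentres, C3 (S) and C5 (R) place the hydroxyl and the side chain trans on the ring, which corresponds to a syn-3,5-diol in the open hydroxy acid, and C9 (R) and C11 (S) form an anti-1,3-dimethoxy pair. C5 and C9 stand in a 1,5-relationship across the C6=C7 alkene, so neither pair can steer the other and each needs its own source of absolute configuration. The β-hydroxy lactone loses water to the conjugated lactone under base or strong acid, and the allylic C5–O bond is similarly labile. The C11 methoxy group is allylic and conjugated with the styrene, so it can ionise under acid with loss of configuration or shift of oxygen to C13, and the styrene itself rules out hydrogenation and dissolving metals and makes olefin metathesis unselective. The hard parts are the acyclic anti pair next to a styrene, and joining the two halves through an E alkene while C5 is set. The plan rests on one feature: C10 to C13 with the phenyl ring is the skeleton of benzalacetone (4), whose ketone oxygen becomes the C11 oxygen and whose methyl carbon becomes C10, bonded to an aldehyde carbon that becomes C9 with its oxygen.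

## Retrosynthetic reasoning

**Lactone C1–O bond.** The ring of target 21 is opened at the ester bond between C1 and the C5 oxygen, giving dihydroxy ester 20 and, one protecting group earlier, silyl ether 19. The β-hydroxy lactone is the most fragile part of the molecule, so it is formed last under mild conditions. Only the C5 hydroxyl can reach C1 through a six-membered ring, so the closure is unambiguous.

**C5–C6 bond.** 19 is cut between the carbinol carbon C5 and the alkene carbon C6 into terminal alkyne 12 (C6 to C13) and aldehyde ester 16 (C1 to C5). This cut separates the two stereochemical pairs, which cannot communicate anyway. The forward reaction is a syn hydrometallation of 12 to the E-alkenyl metal (17, then 18) and a ligand-controlled addition to 16, so it delivers the E geometry and C5 together. A cut at C6=C7 by olefination would need an epimerisable α-oxygenated aldehyde at C5, and a cut at C7–C8 would leave an alkyne to reduce.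

**C1–C5 fragment.** In 16, C3 is the middle carbon of a five-carbon chain whose two ends are both at the carboxyl level. It therefore maps onto the meso anhydride 13. A desymmetrising alcoholysis to hemiester 14 sets C3 and tells the two ends apart in one step. Reduction of the acid end (15) and re-oxidation give 16.

**C6 and the methyl ethers.** Alkyne 12 comes from aldehyde 11 by a one-carbon homologation that adds C6. 11 comes from alcohol 10 and silyl ether 9. Both methyl ethers of 9 are installed together on diol 8, so the two hydroxyls never have to be told apart.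

**C9–C10 bond and C11–H bond (the key disconnection).** Diol 8 is the deacylated form of monoester 7. 7 is cut at C9–C10 and at the C11–H bond into benzalacetone 4 and two molecules of aldehyde 3. In the forward sense the enolate of 4 adds to 3 (aldolate 5), 5 picks up a second molecule of 3 (hemiacetal 6), and 6 hands its hydride to the C11 ketone. One operation thus forms the only new skeletal bond of this fragment and both stereocentres, and the styrene is bought ready-made. No other cut delivers the anti pair and the C12=C13 alkene from two commodity chemicals.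

**Aldehyde 3.** 3 is the oxidation product of mono-silyl ether 2, which comes from the symmetric diol 1.

## Alternatives that were turned down

**Alternative 1:** The lactone half is traced back to the seven-membered lactone (4S,6R)-4,6-bis(tert-butyldimethylsilyloxy)oxepan-2-one A2. A2 would come from the meso ketone cis-3,5-bis(tert-butyldimethylsilyloxy)cyclohexan-1-one A1, itself reached by dearomatising a cheap symmetric aromatic feedstock.
- Forward key step: an enzymatic Baeyer–Villiger oxidation (flavin monooxygenase, NADPH, O2) inserts oxygen next to one of the two enantiotopic α-carbons of A1 and gives A2.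
- For: both lactone stereocentres come from one catalytic step on an achiral substrate, and the feedstock is cheap.
- Against: a ketone flanked by two bulky silyl ethers, as in A1, is an uncertain substrate for such enzymes, and cofactor recycling is needed. A2 must then be opened, its ring CH2–O carbon (C6 of the target) oxidised to an epimerisable α-silyloxy aldehyde, and joined by an E-selective olefination to a C7–C13 partner. That partner must still carry the anti C9/C11 pair, so the hardest problem is untouched.
- Comparison: on C3/C5 this alternative is stronger, because one event of enzyme-level selectivity replaces the two catalyst-controlled steps 9 and 12. The chosen strategy offers instead a one-step answer to C9/C11 and the styrene, ordinary reagents throughout, and a C1–C5 piece three steps from a commercial anhydride.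

**Alternative 2:** The C5–O bond and the C6=C7 alkene are traced back to the transposed allylic alcohol methyl (3S,5E,9R,11S,12E)-3,7-dihydroxy-9,11-dimethoxy-13-phenyltrideca-5,12-dienoate A4, with C7 as either epimer.
- Forward key step: Re2O7 turns the C7 hydroxyl of A4 into a perrhenate ester that shifts [3,3] reversibly. The isomer whose C5 oxygen is syn to the C3 hydroxyl is trapped with benzaldehyde dimethyl acetal A5 as the all-equatorial 2,4,6-cis dioxane methyl 2-[(2R,4S,6R)-6-[(1E,4R,6S,7E)-4,6-dimethoxy-8-phenylocta-1,7-dienyl]-2-phenyl-1,3-dioxan-4-yl]acetate A3.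
- For: the step is stereoconvergent and thermodynamically driven. C5 and the E alkene of A3 are set from C3 alone with no chiral reagent, A5 is an inexpensive trap, and the C7 alcohol of A4 can be made without control.
- Against: the same cation-like conditions act on the C11 cinnamyl methyl ether, which ionises even more readily, so C11 may scramble or its oxygen may move to C13. A4 already contains the whole C9/C11 array, so that problem is only moved. Removal of the benzylidene acetal from A3 and lactonisation add steps, and the route is linear.
- Comparison: on C5 this alternative is stronger, since substrate control replaces the ligand control of step 12. The chosen strategy offers convergence, direct access to C9/C11, and no strongly Lewis-acidic medium while the cinnamyl ether is present.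

**Alternative 3:** The chain is cut at C7–C8 into the acetonide alkyne tert-butyl{2-[(4R,6R)-6-ethynyl-2,2-dimethyl-1,3-dioxan-4-yl]ethoxy}dimethylsilane A7 and the terminal epoxide (2S)-2-[(2S,3E)-2-methoxy-4-phenylbut-3-en-1-yl]oxirane A8.
- Forward key step: the lithium acetylide of A7, with BF3·OEt2, opens A8 at its unsubstituted carbon to give the homopropargylic alcohol (1E,3S,5R)-8-[(4R,6R)-6-[2-(tert-butyldimethylsilyloxy)ethyl]-2,2-dimethyl-1,3-dioxan-4-yl]-3-methoxy-1-phenyloct-1-en-7-yn-5-ol A6.
- For: this is among the most dependable fragment unions. It is convergent, the C9 configuration arrives untouched from the epoxide A8, and the acetonide of A7 secures the syn C3/C5 relation.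
- Against: in A6 the C6–C7 unit is an alkyne, and its E-selective reduction without a free propargylic hydroxyl calls for dissolving-metal or multi-step conditions that endanger the styrene and the cinnamyl ether. C1 of A6 is a silyl ether and needs two late oxidations. The C9 hydroxyl of A6 must be methylated separately from C11. BF3 meets the cinnamyl ether of A8, and both fragments are long to make.
- Comparison: on reliability of the coupling and on convergence this alternative is stronger than step 12. The chosen strategy offers the E alkene directly at the right oxidation level, C1 already as an ester, both methyl ethers in one operation, and the C9/C11 pair in one step.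

Key step: step 3

Assumption: in the steps where a chiral catalyst or ligand decides absolute configuration (3, 9 and 12, and their fallbacks), the antipode written is the one expected by analogy to give the configuration drawn. It would be confirmed on the first run (MTPA esters of 8 and 19, rotation of 14), and the mirror-image ligand is available in each case.

## Route

**Step 1**
Reactants: 1 propane-1,3-diol
Product: 2 3-(tert-butyldimethylsilyloxy)propan-1-ol
Conditions: NaH (1.0 equiv), THF, 0 °C → rt; then TBSCl (1.0 equiv), rt
Reagents that add atoms: tert-butyldimethylsilyl chloride, C[Si](C)(Cl)C(C)(C)C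
Why: O-silylation of the sparingly soluble monosodium alkoxide; only one hydroxyl is deprotonated, so the symmetric diol should give mainly the mono-ether.

**Step 2**
Reactants: 2 3-(tert-butyldimethylsilyloxy)propan-1-ol
Product: 3 3-(tert-butyldimethylsilyloxy)propanal
Conditions: 2,2,6,6-tetramethylpiperidin-1-oxyl (TEMPO, 10 mol%), PhI(OAc)2 (1.1 equiv), CH2Cl2, rt
Reagents that add atoms: none
Why: Oxoammonium-mediated alcohol oxidation stops at the aldehyde and is free of base, so the β-silyloxy aldehyde should not lose silanol; it is used promptly.

**Step 3**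
Reactants: 4 benzalacetone, (E)-4-phenylbut-3-en-2-one; 3 3-(tert-butyldimethylsilyloxy)propanal (two molecules)
Product: 7 (1E,3S,5R)-7-(tert-butyldimethylsilyloxy)-3-hydroxy-1-phenylhept-1-en-5-yl 3-(tert-butyldimethylsilyloxy)propanoate, via lanthanum aldolate of β-hydroxy enone 5 (not isolated), via hemiacetal alkoxide 6 (not isolated)
Conditions: La(OTf)3 (10 mol%), (R)-BINOL (30 mol%), n-BuLi (56 mol%) [forms LaLi3(binaphthoxide)3], THF, 0 °C → rt, slow addition of 3 (2.2 equiv)
Reagents that add atoms: none
Why: The lanthanum–lithium binaphthoxide enolises 4 at its only enolisable position, the methyl group, and the enolate adds reversibly to the carbonyl of 3, forming the C9–C10 bond and aldolate 5. Aldolate 5 adds to a second molecule of 3 to give hemiacetal alkoxide 6, whose carbinol hydrogen passes to the C11 ketone through a chair-like six-membered array (hemiacetal C–H, O, C9, C10, C11) held by the metal bridging the hemiacetal and ketone oxygens, so the hemiacetal ends as the C9 ester. This is an aldol–Tishchenko reaction; the closest known types are the lanthanide binaphthoxide-catalysed coupling of a ketone with two aldehyde molecules and the Evans–Tishchenko reduction of β-hydroxy ketones. No ring is closed and one skeletal bond is made. C9 is controlled by the catalyst: the hydride shift is irreversible, the two enantiomers of 5 interconvert by retro-aldol, and the binaphthoxide framework should let only one of them pass through the chair (a dynamic kinetic resolution). C11 is controlled by C9, because the C9 substituent sits equatorial in the chair and the new C11 hydroxyl forms anti to the C9 oxygen. The step needs 1,2- and not 1,4-reduction of the enone, which the intramolecular delivery to the carbonyl carbon secures, and cross- over self-condensation of the enolisable aldehyde, which slow addition of 3 is meant to favour. A 1,3-acyl shift of the ester to the C11 oxygen would be harmless, since step 4 removes the acyl group.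

**Step 4**
Reactants: 7 (1E,3S,5R)-7-(tert-butyldimethylsilyloxy)-3-hydroxy-1-phenylhept-1-en-5-yl 3-(tert-butyldimethylsilyloxy)propanoate
Product: 8 (1E,3S,5R)-7-(tert-butyldimethylsilyloxy)-1-phenylhept-1-ene-3,5-diol
Conditions: K2CO3 (cat.), MeOH, 0 °C → rt
Reagents that add atoms: none
Why: Base-catalysed transesterification transfers the acyl group to methanol; the primary silyl ether and the cinnamyl alcohol are inert, the stereocentres are untouched, and either monoester regioisomer gives the same diol.

**Step 5**
Reactants: 8 (1E,3S,5R)-7-(tert-butyldimethylsilyloxy)-1-phenylhept-1-ene-3,5-diol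
Product: 9 tert-butyl{[(3R,5S,6E)-3,5-dimethoxy-7-phenylhept-6-en-1-yl]oxy}dimethylsilane
Conditions: Me3OBF4 (4 equiv), 1,8-bis(dimethylamino)naphthalene (5 equiv), CH2Cl2, 0 °C → rt
Reagents that add atoms: trimethyloxonium tetrafluoroborate, C[O+](C)C.F[B-](F)(F)F
Why: O-Methylation with an oxonium salt buffered by a hindered amine etherifies both secondary hydroxyls without forming alkoxides, which avoids silyl migration from the C7 oxygen to the C9 oxygen; C9 and C11 keep their configuration.

**Step 6**
Reactants: 9 tert-butyl{[(3R,5S,6E)-3,5-dimethoxy-7-phenylhept-6-en-1-yl]oxy}dimethylsilane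
Product: 10 (3R,5S,6E)-3,5-dimethoxy-7-phenylhept-6-en-1-ol
Conditions: TBAF, THF, 0 °C → rt
Reagents that add atoms: none
Why: Fluoride-induced cleavage of the Si–O bond; 9 has no base-sensitive group.

**Step 7**
Reactants: 10 (3R,5S,6E)-3,5-dimethoxy-7-phenylhept-6-en-1-ol
Product: 11 (3S,5S,6E)-3,5-dimethoxy-7-phenylhept-6-enal
Conditions: 2,2,6,6-tetramethylpiperidin-1-oxyl (10 mol%), PhI(OAc)2 (1.1 equiv), CH2Cl2, rt
Reagents that add atoms: none
Why: The oxoammonium oxidation is base-free, so the β-methoxy aldehyde should not lose methanol, and the styrene is untouched; the descriptor at the C9 carbon changes from R to S only because the CIP ranking of its neighbours changes.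

**Step 8**
Reactants: 11 (3S,5S,6E)-3,5-dimethoxy-7-phenylhept-6-enal
Product: 12 [(1E,3S,5R)-3,5-dimethoxyoct-1-en-7-yn-1-yl]benzene
Conditions: dimethyl (1-diazo-2-oxopropyl)phosphonate, K2CO3, MeOH, 0 °C → rt
Reagents that add atoms: dimethyl (1-diazo-2-oxopropyl)phosphonate, CC(=O)C(=[N+]=[N-])P(=O)(OC)OC
Why: Seyferth–Gilbert homologation in its Ohira–Bestmann form: methanolysis releases the diazomethylphosphonate anion, which olefinates the aldehyde; loss of N2 and a 1,2-hydrogen shift of the alkylidene carbene give the terminal alkyne and add C6. Carbonate at low temperature keeps β-elimination slow.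

**Step 9**
Reactants: 13 3-(tert-butyldimethylsilyloxy)glutaric anhydride, 4-(tert-butyldimethylsilyloxy)oxane-2,6-dione
Product: 14 (3S)-3-(tert-butyldimethylsilyloxy)-5-methoxy-5-oxopentanoic acid
Conditions: MeOH (10 equiv), (DHQD)2AQN [hydroquinidine anthraquinone-1,4-diyl diether] (10 mol%), Et2O, −40 °C
Reagents that add atoms: methanol, CO
Why: Desymmetrising alcoholysis of a meso anhydride under general-base catalysis by the quinuclidine nitrogen of the cinchona-derived catalyst; its chiral pocket selects one of the two enantiotopic carbonyls, which fixes C3 and differentiates the chain ends.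

**Step 10**
Reactants: 14 (3S)-3-(tert-butyldimethylsilyloxy)-5-methoxy-5-oxopentanoic acid
Product: 15 methyl (3S)-3-(tert-butyldimethylsilyloxy)-5-hydroxypentanoate
Conditions: BH3·SMe2, THF, 0 °C → rt; MeOH/H2O work-up
Reagents that add atoms: none
Why: Borane reduces a carboxylic acid through its acyloxyborane much faster than an ester, so only the acid end should become the primary alcohol; C3 is not touched.

**Step 11**
Reactants: 15 methyl (3S)-3-(tert-butyldimethylsilyloxy)-5-hydroxypentanoate
Product: 16 methyl (3S)-3-(tert-butyldimethylsilyloxy)-5-oxopentanoate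
Conditions: 2,2,6,6-tetramethylpiperidin-1-oxyl (10 mol%), PhI(OAc)2 (1.1 equiv), CH2Cl2, rt
Reagents that add atoms: none
Why: Base-free oxoammonium oxidation of the primary alcohol; 15 is oxidised without delay because the δ-hydroxy ester can lactonise, and 16 is used at once because it can lose silanol on standing.

**Step 12**
Reactants: 12 [(1E,3S,5R)-3,5-dimethoxyoct-1-en-7-yn-1-yl]benzene; 16 methyl (3S)-3-(tert-butyldimethylsilyloxy)-5-oxopentanoate
Product: 19 methyl (3S,5R,6E,9R,11S,12E)-3-(tert-butyldimethylsilyloxy)-5-hydroxy-9,11-dimethoxy-13-phenyltrideca-6,12-dienoate, via alkenylzirconocene chloride 17 (not isolated), via alkenyl(methyl)zinc 18 (not isolated)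
Conditions: Cp2Zr(H)Cl (1.1 equiv), CH2Cl2, rt; Me2Zn (1.1 equiv), toluene, −65 °C; (−)-MIB [(2S)-3-exo-morpholinoisoborneol] (10 mol%), then 16, −30 → 0 °C; aq. NaHCO3
Reagents that add atoms: none
Why: Hydrozirconation adds Zr–H syn across the terminal alkyne with zirconium on the terminal carbon, giving E-alkenyl species 17; the alkyne reacts far faster than the 1,2-disubstituted styrene. Zirconium-to-zinc transmetalation gives 18, and the amino alcohol ligand accelerates the alkenylzinc addition and should direct it to the Si face of 16, which sets C5 as R (syn to C3); the methyl ester is tolerated by organozinc reagents.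

**Step 13**
Reactants: 19 methyl (3S,5R,6E,9R,11S,12E)-3-(tert-butyldimethylsilyloxy)-5-hydroxy-9,11-dimethoxy-13-phenyltrideca-6,12-dienoate
Product: 21 (4S,6R)-6-[(1E,4R,6S,7E)-4,6-dimethoxy-8-phenylocta-1,7-dien-1-yl]-4-hydroxyoxan-2-one (the target), via dihydroxy ester 20 (not isolated)
Conditions: HF·pyridine, pyridine, THF, 0 °C → rt; then pyridinium p-toluenesulfonate (cat.), CH2Cl2, rt
Reagents that add atoms: none
Why: Buffered fluoride cleaves the C3 silyl ether to 20, and mild acid-catalysed intramolecular transesterification by the C5 hydroxyl closes the six-membered lactone (the C3 hydroxyl could only form a four-membered ring). Neither medium should be acidic enough to ionise the cinnamyl ether or dehydrate the β-hydroxy lactone, and no stereocentre is touched.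

## Compound list

1 | propane-1,3-diol | OCCCO | starting material
2 | 3-(tert-butyldimethylsilyloxy)propan-1-ol | OCCCO[Si](C)(C)C(C)(C)C | intermediate
3 | 3-(tert-butyldimethylsilyloxy)propanal | O=CCCO[Si](C)(C)C(C)(C)C | intermediate
4 | benzalacetone, (E)-4-phenylbut-3-en-2-one | CC(=O)/C=C/c1ccccc1 | starting material
5 | (1E,5R)-7-(tert-butyldimethylsilyloxy)-5-hydroxy-1-phenylhept-1-en-3-one (present as its lanthanum aldolate) | O=C(/C=C/c1ccccc1)C[C@@H](CCO[Si](C)(C)C(C)(C)C)O | intermediate (not isolated)
6 | (1E,5R)-7-(tert-butyldimethylsilyloxy)-5-[3-(tert-butyldimethylsilyloxy)-1-hydroxypropoxy]-1-phenylhept-1-en-3-one (present as its alkoxide; hemiacetal carbon transient and unspecified) | O=C(/C=C/c1ccccc1)C[C@@H](CCO[Si](C)(C)C(C)(C)C)OC(O)CCO[Si](C)(C)C(C)(C)C | intermediate (not isolated)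
7 | (1E,3S,5R)-7-(tert-butyldimethylsilyloxy)-3-hydroxy-1-phenylhept-1-en-5-yl 3-(tert-butyldimethylsilyloxy)propanoate | O[C@H](/C=C/c1ccccc1)C[C@@H](CCO[Si](C)(C)C(C)(C)C)OC(=O)CCO[Si](C)(C)C(C)(C)C | intermediate
8 | (1E,3S,5R)-7-(tert-butyldimethylsilyloxy)-1-phenylhept-1-ene-3,5-diol | O[C@H](/C=C/c1ccccc1)C[C@@H](CCO[Si](C)(C)C(C)(C)C)O | intermediate
9 | tert-butyl{[(3R,5S,6E)-3,5-dimethoxy-7-phenylhept-6-en-1-yl]oxy}dimethylsilane | CO[C@H](/C=C/c1ccccc1)C[C@@H](CCO[Si](C)(C)C(C)(C)C)OC | intermediate
10 | (3R,5S,6E)-3,5-dimethoxy-7-phenylhept-6-en-1-ol | CO[C@H](/C=C/c1ccccc1)C[C@@H](CCO)OC | intermediate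
11 | (3S,5S,6E)-3,5-dimethoxy-7-phenylhept-6-enal | CO[C@H](/C=C/c1ccccc1)C[C@@H](CC=O)OC | intermediate
12 | [(1E,3S,5R)-3,5-dimethoxyoct-1-en-7-yn-1-yl]benzene | CO[C@H](/C=C/c1ccccc1)C[C@@H](CC#C)OC | intermediate
13 | 3-(tert-butyldimethylsilyloxy)glutaric anhydride, 4-(tert-butyldimethylsilyloxy)oxane-2,6-dione | O=C1CC(O[Si](C)(C)C(C)(C)C)CC(=O)O1 | starting material
14 | (3S)-3-(tert-butyldimethylsilyloxy)-5-methoxy-5-oxopentanoic acid | OC(=O)C[C@H](O[Si](C)(C)C(C)(C)C)CC(=O)OC | intermediate
15 | methyl (3S)-3-(tert-butyldimethylsilyloxy)-5-hydroxypentanoate | OCC[C@H](O[Si](C)(C)C(C)(C)C)CC(=O)OC | intermediate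
16 | methyl (3S)-3-(tert-butyldimethylsilyloxy)-5-oxopentanoate | O=CC[C@H](O[Si](C)(C)C(C)(C)C)CC(=O)OC | intermediate
17 | chlorobis(cyclopentadienyl)[(1E,4R,6S,7E)-4,6-dimethoxy-8-phenylocta-1,7-dien-1-yl]zirconium (cyclopentadienyl rings drawn σ-bonded) | CO[C@H](C/C=C/[Zr](Cl)(C1C=CC=C1)C1C=CC=C1)C[C@@H](/C=C/c1ccccc1)OC | intermediate (not isolated)
18 | [(1E,4R,6S,7E)-4,6-dimethoxy-8-phenylocta-1,7-dien-1-yl](methyl)zinc | CO[C@H](C/C=C/[Zn]C)C[C@@H](/C=C/c1ccccc1)OC | intermediate (not isolated)
19 | methyl (3S,5R,6E,9R,11S,12E)-3-(tert-butyldimethylsilyloxy)-5-hydroxy-9,11-dimethoxy-13-phenyltrideca-6,12-dienoate | CO[C@H](C/C=C/[C@H](O)C[C@H](O[Si](C)(C)C(C)(C)C)CC(=O)OC)C[C@@H](/C=C/c1ccccc1)OC | intermediate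
20 | methyl (3S,5R,6E,9R,11S,12E)-3,5-dihydroxy-9,11-dimethoxy-13-phenyltrideca-6,12-dienoate | CO[C@H](C/C=C/[C@H](O)C[C@H](O)CC(=O)OC)C[C@@H](/C=C/c1ccccc1)OC | intermediate (not isolated)
21 | (4S,6R)-6-[(1E,4R,6S,7E)-4,6-dimethoxy-8-phenylocta-1,7-dien-1-yl]-4-hydroxyoxan-2-one | CO[C@H](C/C=C/[C@H]1C[C@H](O)CC(=O)O1)C[C@@H](/C=C/c1ccccc1)OC | target

## Step count and least certain steps

Total step count: 13. Longest linear sequence: 10 steps (steps 1 to 8, 12 and 13, from propane-1,3-diol). The C1–C5 branch contributes 3 steps (9 to 11) before the union.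

**Step 3 (key step).** Several processes threaten it.
- Self-condensation of the enolisable aldehyde 3 (aldol and Tishchenko pathways) may outrun enolisation of 4.
- Silanol may be lost by β-elimination.
- Retro-aldol of the aliphatic aldolate may be too slow for the dynamic resolution, which would erode enantioselectivity.
- The aldolate oxygen may add in conjugate fashion to C13.

Fallback (sets out from 4 and 3, comes back at 8): the two events are separated. Ketone 4 is enolised at its methyl group with (+)-Ipc2BCl and Et3N (Et2O, −78 °C), the boron enolate adds to 3, and oxidative work-up gives 5 as an isolated β-hydroxy enone. Its hydroxyl then directs an anti-selective intramolecular hydride delivery from Me4NBH(OAc)3 (MeCN/AcOH, −30 °C; Evans–Saksena reduction), which gives 8 directly and makes step 4 unnecessary. Absolute control then rests on a stoichiometric boron ligand and not on a catalytic resolution. No compound outside the compound list is made on this path, hence the entry F0.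

**Step 12.** Lewis-acidic zirconocene residues may drive a ligand-free background addition, and the C3 silyloxy group may oppose the ligand, so facial selectivity at C5 may be poor. Methyl transfer from zinc and over-hydrozirconation of the styrene are lesser risks.

Fallback (sets out from 12 and 16, comes back at 20): C5 is set by C3 and not by a ligand. Alkenylzinc 18 is added to 16 without ligand, giving 19 mixed with its C5 epimer, methyl (3S,5S,6E,9R,11S,12E)-3-(tert-butyldimethylsilyloxy)-5-hydroxy-9,11-dimethoxy-13-phenyltrideca-6,12-dienoate F1. MnO2 oxidises the mixture to the enone methyl (3S,6E,9R,11S,12E)-3-(tert-butyldimethylsilyloxy)-9,11-dimethoxy-5-oxo-13-phenyltrideca-6,12-dienoate F2. HF·pyridine removes the silyl group to give methyl (3S,6E,9R,11S,12E)-3-hydroxy-9,11-dimethoxy-5-oxo-13-phenyltrideca-6,12-dienoate F3. A Narasaka–Prasad reduction (Et2BOMe, NaBH4, THF/MeOH, −78 °C) then delivers hydride 1,2 and sets the new hydroxyl syn to the C3 hydroxyl through the boron chelate, giving 20, which is closed with pyridinium p-toluenesulfonate as in step 13.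

**Step 8.** Carbonate in methanol may trigger loss of methanol from the β-methoxy aldehyde (E1cB) before the homologation takes place.

Fallback (sets out from 11, comes back at 12): the alkyne is made by the Corey–Fuchs sequence, which keeps the aldehyde away from alkoxide. CBr4/PPh3 (CH2Cl2, 0 °C, Et3N buffer) converts 11 into [(1E,3S,5R)-8,8-dibromo-3,5-dimethoxyocta-1,7-dien-1-yl]benzene F4. n-BuLi (2 equiv, THF, −78 °C) followed by water gives 12 by bromine–lithium exchange and 1,2-shift.

**Step 13.** Acid may ionise the C11 cinnamyl ether (loss of configuration or allylic shift) or dehydrate the β-hydroxy lactone, or ring closure may stay incomplete.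

Fallback (sets out from 19, comes back at 21): an acid-free end game. Buffered fluoride (TBAF/AcOH, THF) gives 20, which is isolated. LiOH in THF/H2O saponifies it to (3S,5R,6E,9R,11S,12E)-3,5-dihydroxy-9,11-dimethoxy-13-phenyltrideca-6,12-dienoic acid F5. Carbodiimide activation (EDC·HCl, CH2Cl2, 0 °C) closes the six-membered lactone through the C5 hydroxyl to give 21.

**Step 9.** Discrimination between the two enantiotopic carbonyls may be incomplete, which would later show up as diastereomers of 19, or the catalyst antipode may favour the mirror image.

Fallback (sets out from 13, comes back at 14): a diastereoselective opening replaces the enantioselective one. 13 is opened with (R)-1-(naphthalen-1-yl)ethanol and 4-(dimethylamino)pyridine at −78 °C to give (3R)-3-(tert-butyldimethylsilyloxy)-5-[(1R)-1-(naphthalen-1-yl)ethoxy]-5-oxopentanoic acid F6, which is freed from its minor diastereomer by crystallisation or chromatography. Me3SiCHN2 (MeOH/toluene) gives the mixed diester 1-methyl 5-[(1R)-1-(naphthalen-1-yl)ethyl] (3R)-3-(tert-butyldimethylsilyloxy)pentanedioate F7. Hydrogenolysis of the benzylic ester (H2, Pd/C, EtOAc) gives 14.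

## Further compounds

F0 | step 3 | none | none
F1 | step 12 | methyl (3S,5S,6E,9R,11S,12E)-3-(tert-butyldimethylsilyloxy)-5-hydroxy-9,11-dimethoxy-13-phenyltrideca-6,12-dienoate | CO[C@H](C/C=C/[C@@H](O)C[C@H](O[Si](C)(C)C(C)(C)C)CC(=O)OC)C[C@@H](/C=C/c1ccccc1)OC
F2 | step 12 | methyl (3S,6E,9R,11S,12E)-3-(tert-butyldimethylsilyloxy)-9,11-dimethoxy-5-oxo-13-phenyltrideca-6,12-dienoate | CO[C@H](C/C=C/C(=O)C[C@H](O[Si](C)(C)C(C)(C)C)CC(=O)OC)C[C@@H](/C=C/c1ccccc1)OC
F3 | step 12 | methyl (3S,6E,9R,11S,12E)-3-hydroxy-9,11-dimethoxy-5-oxo-13-phenyltrideca-6,12-dienoate | CO[C@H](C/C=C/C(=O)C[C@H](O)CC(=O)OC)C[C@@H](/C=C/c1ccccc1)OC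
F4 | step 8 | [(1E,3S,5R)-8,8-dibromo-3,5-dimethoxyocta-1,7-dien-1-yl]benzene | CO[C@H](/C=C/c1ccccc1)C[C@@H](CC=C(Br)Br)OC
F5 | step 13 | (3S,5R,6E,9R,11S,12E)-3,5-dihydroxy-9,11-dimethoxy-13-phenyltrideca-6,12-dienoic acid | CO[C@H](C/C=C/[C@H](O)C[C@H](O)CC(=O)O)C[C@@H](/C=C/c1ccccc1)OC
F6 | step 9 | (3R)-3-(tert-butyldimethylsilyloxy)-5-[(1R)-1-(naphthalen-1-yl)ethoxy]-5-oxopentanoic acid | C[C@@H](OC(=O)C[C@H](O[Si](C)(C)C(C)(C)C)CC(=O)O)c1cccc2ccccc12
F7 | step 9 | 1-methyl 5-[(1R)-1-(naphthalen-1-yl)ethyl] (3R)-3-(tert-butyldimethylsilyloxy)pentanedioate | C[C@@H](OC(=O)C[C@H](O[Si](C)(C)C(C)(C)C)CC(=O)OC)c1cccc2ccccc12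
A1 | alternative 1 | cis-3,5-bis(tert-butyldimethylsilyloxy)cyclohexan-1-one (meso) | O=C1C[C@H](O[Si](C)(C)C(C)(C)C)C[C@H](O[Si](C)(C)C(C)(C)C)C1
A2 | alternative 1 | (4S,6R)-4,6-bis(tert-butyldimethylsilyloxy)oxepan-2-one | O=C1C[C@@H](O[Si](C)(C)C(C)(C)C)C[C@@H](O[Si](C)(C)C(C)(C)C)CO1
A3 | alternative 2 | methyl 2-[(2R,4S,6R)-6-[(1E,4R,6S,7E)-4,6-dimethoxy-8-phenylocta-1,7-dienyl]-2-phenyl-1,3-dioxan-4-yl]acetate | COC(=O)C[C@@H]1C[C@H](/C=C/C[C@@H](OC)C[C@@H](/C=C/c2ccccc2)OC)O[C@H](c2ccccc2)O1
A4 | alternative 2 | methyl (3S,5E,9R,11S,12E)-3,7-dihydroxy-9,11-dimethoxy-13-phenyltrideca-5,12-dienoate (C7 either epimer) | COC(=O)C[C@@H](O)C/C=C/C(O)C[C@@H](OC)C[C@@H](/C=C/c1ccccc1)OC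
A5 | alternative 2 | benzaldehyde dimethyl acetal | COC(OC)c1ccccc1
A6 | alternative 3 | (1E,3S,5R)-8-[(4R,6R)-6-[2-(tert-butyldimethylsilyloxy)ethyl]-2,2-dimethyl-1,3-dioxan-4-yl]-3-methoxy-1-phenyloct-1-en-7-yn-5-ol | O[C@H](CC#C[C@H]1C[C@@H](CCO[Si](C)(C)C(C)(C)C)OC(C)(C)O1)C[C@@H](/C=C/c1ccccc1)OC
A7 | alternative 3 | tert-butyl{2-[(4R,6R)-6-ethynyl-2,2-dimethyl-1,3-dioxan-4-yl]ethoxy}dimethylsilane | C#C[C@H]1C[C@@H](CCO[Si](C)(C)C(C)(C)C)OC(C)(C)O1
A8 | alternative 3 | (2S)-2-[(2S,3E)-2-methoxy-4-phenylbut-3-en-1-yl]oxirane | CO[C@H](/C=C/c1ccccc1)C[C@H]1CO1
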